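## Analysis of the target

Numbering used for the target and all intermediates: ring A is the cyclohexane with C1 = C(CH3)2, C2 = CH–OH, C3 and C4 = CH2, C5 = C(CH3)(OH) and C6 = CH; the chain is C7H2–C8H2–C9(CH3)(OH)–C10H2–C11H2–O, and that oxygen is the 7-oxygen of the coumarin (rings B and C). The compound is a monocyclic farnesane tetraol, etherified at C11 with umbelliferone, with four stereocentres: C2 (R), C5 (S), C6 (S) and C9 (R). On ring A the hydroxyls at C2 and C5 are cis to each other (1,4) and both trans to the C6 chain, and C5–CH3 is cis to the chain; in the chair with an equatorial chain, C2–OH and C5–CH3 are axial. C9 lies four bonds from C6 and its two larger arms are both CH2CH2 groups, so it cannot be relayed from the ring and needs reagent control. The coumarin (an enoate lactone) does not tolerate hydrides, organometallics, strong base or unselective hydrogenation, and the two tertiary alcohols do not tolerate acid. The hard points are C6, wedged between two fully substituted carbons, and the axial C2–OH and equatorial C5–OH, which are the epimers that a chair epoxy-ene cyclisation and a methyl addition to a C5 ketone do not deliver. The feature that invites the key move is the cis-1,4-dioxygenated array O–C2–C3–C4–C5–O of ring A with both oxygens on the face opposite the C6 chain: it is the reduced form of a 2,3-dioxabicyclo[2.2.2]octene, the [4+2] adduct of the ring A diene C2=C3–C4=C5.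

## Retrosynthetic reasoning

**C11–O aryl ether.** Target 20 is cut at the C11–O bond into tetraol 18 and umbelliferone 19. Cutting here last keeps the coumarin away from every organometallic, hydride and hydrogenation step. The forward reaction has to etherify one primary hydroxyl in the presence of one hindered secondary and two tertiary hydroxyls.

**C2–O and C5–O together (key disconnection).** Tetraol 18 is the hydrogenation product of endoperoxide 17, and 17 is the hetero-[4+2] photooxygenation adduct of diene 16. Both ring C–O bonds are cut at once because they are cis and both anti to the chain. The precursor 16 has one ring stereocentre instead of three and no ring oxygen. The forward step has to add to the face of the diene opposite the C6 chain.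

**C9 carbinol.** Diol 16 is traced to epoxy alcohol 15 (C10–H by hydride opening) and 15 to the (E)-allylic alcohol 14 (C9–O by asymmetric epoxidation). This sets C9 by the reagent alone, independent of the remote C6, and gives the 1,3-diol directly.

**C9–CH3 and C10–C11.** Allylic alcohol 14 is cut to the terminal alkyne 12 by a methyl-metalation and capture of the alkenylmetal 13 with a one-carbon carbonyl electrophile. This fixes the E geometry by syn addition. Alkyne 12 comes from its silyl-protected form 11.

**Ring diene.** Diene 11 is traced to dienyl triflate 10 and that to the α'-methyl enone 8. The C4 oxygen of the enone, having served to introduce C5–CH3 and the C4=C5 double bond, is removed by reduction. C6 is never acidic in this series, so its configuration is safe.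

**C5–CH3 and C6–C7.** Enone 8 is cut to enone 6 (enolate methylation). Enone 6 is cut at C6–C7 to the achiral dienone 1 and the dialkylzinc 4, made from bromide 2 through 3. The desymmetrising conjugate addition creates C6, the only stereocentre from which the ring is later controlled, by catalyst control.

## Alternatives that were turned down

**Alternative 1:** the textbook carbonyl-addition disconnection. C5–CH3 is cut to give a C5 ketone A1 (C2 oxygen protected), and C2–OH would come from a separate ketone reduction. The forward key step is methylmagnesium bromide addition to A1.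
- A methyl nucleophile adds to a 2-alkylcyclohexanone mainly from the equatorial direction, and axial attack at C5 is further blocked by the syn-axial C1 methyl. The expected product is therefore A2, with C5–OH axial and cis to the chain, the C5 epimer.
- A1 has its chain on the α-carbon between the carbonyl and the quaternary C1. That position is hard to alkylate and epimerisable.
- Each ring stereocentre would be set in a step of its own, so the route is long and the stereochemical outcome works against the target.

**Alternative 2:** the biosynthesis-like disconnection of the C1–C6 bond. The acyclic epoxide A3 would be cyclised with a Lewis acid, the C5=C6 double bond opening the epoxide at C1 and water capturing the C5 cation.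
- The chair transition state places C2–OH equatorial and cis to the chain. The product would be A4, the C2 epimer of 20.
- Correcting C2 needs an oxidation and a bulky-hydride reduction, and the hydride is not compatible with the coumarin.
- The C9 hydroxyl would capture the C5 cation through a six-membered transition state faster than water. Water-terminated cation–olefin cyclisations are also generally inefficient against proton loss.
- The result is a low-yielding key step plus a protecting group and a two-step stereochemical repair.

**Alternative 3:** cutting the same C1–C6 bond in a pericyclic sense. The acyclic (6E,8Z)-triene A5 would close by thermal 6π-electrocyclisation to the ring A diene A6, followed by the same photooxygenation as in the chosen route.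
- This is the shortest way to the diene, but the closure creates C6 with no control relative to the remote C9, so A6 would form as both C6 epimers.
- A (Z)-triene with methyl groups on its termini undergoes 1,7-hydrogen shifts more easily than it closes, which scrambles the triene constitution.
- The closure needs high temperature because one C1 methyl must turn inward.

Key step: step 9

Assumption: the (S,R,R)-phosphoramidite is taken to deliver the alkyl group so that (5R)-6 results; if the sense of induction is the opposite, its (R,S,S) mirror image is used with nothing else changed.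

## Route

Step 1
Reactants: 1 4,4-dimethylcyclohexa-2,5-dien-1-one; 2 (4-bromobut-1-yn-1-yl)trimethylsilane
Product: 6 (5R)-4,4-dimethyl-5-[4-(trimethylsilyl)but-3-yn-1-yl]cyclohex-2-en-1-one, via alkylmagnesium bromide 3 (not isolated), via dialkylzinc 4 (not isolated), via zinc dienolate 5 (not isolated)
Conditions: 2, Mg, THF; ZnCl2 (0.5 equiv), then 1,4-dioxane, filter; 1, Cu(OTf)2 (2 mol%), (S,R,R)-phosphoramidite from (S)-1,1'-bi-2-naphthol and bis[(R)-1-phenylethyl]amine (4 mol%), toluene, −30 °C; aq NH4Cl
Reagents that add atoms: none
Why: Copper-catalysed asymmetric conjugate addition of a dialkylzinc to a 4,4-disubstituted cyclohexa-2,5-dienone is a known desymmetrisation; the divalent copper salt is reduced in the flask to the active monovalent copper–phosphoramidite complex, which selects one enantiotopic face and so sets C6. The product stays masked as zinc dienolate 5 until work-up, which prevents a second addition, and the silyl alkyne is inert to magnesium, zinc and copper.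

Step 2
Reactants: 6 (5R)-4,4-dimethyl-5-[4-(trimethylsilyl)but-3-yn-1-yl]cyclohex-2-en-1-one
Product: 8 (5R,6R)-4,4,6-trimethyl-5-[4-(trimethylsilyl)but-3-yn-1-yl]cyclohex-2-en-1-one (5,6-trans), via lithium dienolate 7 (not isolated)
Conditions: LiN(iPr)2, THF, −78 °C; MeI, −78 to −20 °C
Reagents that add atoms: iodomethane, CI
Why: Kinetic α'-enolate alkylation; C5 is the only enolisable position because the γ-carbon C1 is quaternary, and methyl iodide should enter trans to the neighbouring C6 chain. The configuration at C5 is of no consequence since C5 becomes sp2 in step 3, and C6 is not acidic.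

Step 3
Reactants: 8 (5R,6R)-4,4,6-trimethyl-5-[4-(trimethylsilyl)but-3-yn-1-yl]cyclohex-2-en-1-one
Product: 10 (3S)-2,4,4-trimethyl-3-[4-(trimethylsilyl)but-3-yn-1-yl]cyclohexa-1,5-dien-1-yl trifluoromethanesulfonate, via lithium dienolate 9 (not isolated)
Conditions: LiN(iPr)2, THF, −78 °C; PhNTf2, −78 to 0 °C
Reagents that add atoms: N-phenylbis(trifluoromethanesulfonimide), O=S(=O)(N(c1ccccc1)S(=O)(=O)C(F)(F)F)C(F)(F)F
Why: α'-Deprotonation of the axial C5–H gives the cross-conjugated dienolate, which is triflated on oxygen (enol triflate formation), creating the C4=C5 double bond next to C2=C3. The C6 stereocentre is β' to the carbonyl and is not touched; its descriptor changes only because the priorities change.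

Step 4
Reactants: 10 (3S)-2,4,4-trimethyl-3-[4-(trimethylsilyl)but-3-yn-1-yl]cyclohexa-1,5-dien-1-yl trifluoromethanesulfonate
Product: 11 trimethyl{4-[(1R)-2,6,6-trimethylcyclohexa-2,4-dien-1-yl]but-1-yn-1-yl}silane
Conditions: Pd(OAc)2 (5 mol%), PPh3 (10 mol%), Bu3N, HCO2H, DMF, 60 °C
Reagents that add atoms: none
Why: Palladium-catalysed formate reduction of a dienyl triflate, the standard way from steroidal dienyl triflates to dienes: oxidative addition to zerovalent palladium, exchange of triflate for formate, loss of CO2 and reductive elimination of C4–H. The silyl-capped alkyne should not be hydropalladated under these conditions, and the temperature is far below that of 1,5-hydrogen shifts in the diene.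

Step 5
Reactants: 11 trimethyl{4-[(1R)-2,6,6-trimethylcyclohexa-2,4-dien-1-yl]but-1-yn-1-yl}silane
Product: 12 (6R)-6-(but-3-yn-1-yl)-1,5,5-trimethylcyclohexa-1,3-diene
Conditions: K2CO3 (0.2 equiv), MeOH, room temperature, under argon
Reagents that add atoms: none
Why: Base-catalysed methanolysis of the C(sp)–Si bond; the diene and C6 are inert to these conditions.

Step 6
Reactants: 12 (6R)-6-(but-3-yn-1-yl)-1,5,5-trimethylcyclohexa-1,3-diene
Product: 14 (2E)-3-methyl-5-[(1R)-2,6,6-trimethylcyclohexa-2,4-dien-1-yl]pent-2-en-1-ol, via alkenylalane 13 (not isolated)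
Conditions: AlMe3 (2.5 equiv), Cp2ZrCl2 (0.25 equiv), CH2Cl2, 0 °C to room temperature; then (CH2O)n, THF, 0 °C to room temperature; aq potassium sodium tartrate
Reagents that add atoms: trimethylaluminium, C[Al](C)C; formaldehyde (as paraformaldehyde), C=O
Why: Zirconium-catalysed carboalumination (Negishi) adds methyl to C9 and aluminium to C10 in a syn fashion, and the alkenylalane adds to formaldehyde with retention, so the (E)-trisubstituted allylic alcohol should form as one isomer. An unactivated conjugated diene is not expected to be carbometalated by this catalyst.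

Step 7
Reactants: 14 (2E)-3-methyl-5-[(1R)-2,6,6-trimethylcyclohexa-2,4-dien-1-yl]pent-2-en-1-ol
Product: 15 [(2R,3R)-3-methyl-3-{2-[(1R)-2,6,6-trimethylcyclohexa-2,4-dien-1-yl]ethyl}oxiran-2-yl]methanol
Conditions: Ti(OiPr)4 (10 mol%), D-(−)-diethyl tartrate (12 mol%), t-BuOOH, 4 Å molecular sieves, CH2Cl2, −20 °C
Reagents that add atoms: tert-butyl hydroperoxide, CC(C)(C)OO
Why: Sharpless asymmetric epoxidation of a geraniol-type allylic alcohol; the tetravalent titanium–D-tartrate complex delivers oxygen to the face that gives the (2R,3R)-epoxide, which fixes C9 as R by reagent control. The ring diene has no directing hydroxyl and should not be epoxidised.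

Step 8
Reactants: 15 [(2R,3R)-3-methyl-3-{2-[(1R)-2,6,6-trimethylcyclohexa-2,4-dien-1-yl]ethyl}oxiran-2-yl]methanol
Product: 16 (3R)-3-methyl-5-[(1R)-2,6,6-trimethylcyclohexa-2,4-dien-1-yl]pentane-1,3-diol
Conditions: NaAlH2(OCH2CH2OMe)2, THF, 0 °C to room temperature; aq potassium sodium tartrate
Reagents that add atoms: none
Why: Hydride is delivered within the C11 alkoxyaluminate to C10, the epoxide carbon next to the carbinol, which is the known route from 2,3-epoxy alcohols to 1,3-diols. The C9–O bond is not broken, so C9 keeps its configuration.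

Step 9
Reactants: 16 (3R)-3-methyl-5-[(1R)-2,6,6-trimethylcyclohexa-2,4-dien-1-yl]pentane-1,3-diol
Product: 17 (3R)-3-methyl-5-[(1S,4R,7S)-1,8,8-trimethyl-2,3-dioxabicyclo[2.2.2]oct-5-en-7-yl]pentane-1,3-diol
Conditions: O2, tetraphenylporphyrin (0.5 mol%), visible light (>500 nm), CH2Cl2, −20 °C
Reagents that add atoms: dioxygen, O=O
Why: Sensitised singlet oxygen adds across C2 and C5 of the ring-locked s-cis diene in a suprafacial hetero-[4+2] cycloaddition, the reaction type by which α-terpinene gives ascaridole and steroidal 5,7-dienes give their 5,8-epidioxides. One ring is closed, the six-membered 1,2-dioxine O–C2–C3=C4–C5–O of a 2,3-dioxabicyclo[2.2.2]oct-5-ene, by concerted bonding of both oxygen atoms from the same face. Suprafaciality fixes the C2–O and C5–O bonds cis to each other, so the two new stereocentres are set as a pair. Their sense relative to C6 comes from facial selection: in the half-chair with a pseudoequatorial chain, the chain face carries the pseudoaxial C1 methyl and the other face only the pseudoaxial C6–H; in the other half-chair the chain itself is pseudoaxial. Every approach syn to the chain therefore has to pass a pseudoaxial alkyl group, while the anti face is open in a populated conformer (Curtin–Hammett), as on the open face of the steroidal dienes. Anti attack gives C2 (R) and C5 (S) with C5–CH3 cis to the chain, as in 20. The step also needs [4+2] to win over the ene reaction at the C5 methyl, which the cisoid cyclic diene secures, and chemoselectivity, which is given because 16 has no other alkene and hydroxyls are inert to singlet oxygen. Low temperature and long-wavelength light keep the peroxide from secondary photochemistry.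

Step 10
Reactants: 17 (3R)-3-methyl-5-[(1S,4R,7S)-1,8,8-trimethyl-2,3-dioxabicyclo[2.2.2]oct-5-en-7-yl]pentane-1,3-diol
Product: 18 (1S,2S,4R)-2-[(3R)-3,5-dihydroxy-3-methylpentyl]-1,3,3-trimethylcyclohexane-1,4-diol
Conditions: H2 (1 atm), Pd/C (5%), EtOAc, room temperature
Reagents that add atoms: none
Why: Catalytic hydrogenation saturates the strained C3=C4 double bond and cleaves the O–O bond, as in the conversion of ascaridole into the cis-1,4-diol. No C–O bond is broken, so C2 and C5 keep the cis-diol configuration set in step 9.

Step 11
Reactants: 18 (1S,2S,4R)-2-[(3R)-3,5-dihydroxy-3-methylpentyl]-1,3,3-trimethylcyclohexane-1,4-diol; 19 umbelliferone (7-hydroxy-2H-chromen-2-one)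
Product: 20 7-({(3R)-5-[(1S,3R,6S)-3,6-dihydroxy-2,2,6-trimethylcyclohexyl]-3-hydroxy-3-methylpentyl}oxy)-2H-chromen-2-one
Conditions: PPh3, diisopropyl azodicarboxylate, THF, 0 °C to room temperature
Reagents that add atoms: none
Why: Mitsunobu etherification of the acidic phenol at the primary C11 hydroxyl by SN2 displacement at a CH2 group, so no stereocentre is involved. The two tertiary hydroxyls and the axial C2 hydroxyl next to the quaternary C1 should not be activated, and the cis-1,4-diol cannot close to an ether by backside attack.

## Compound list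

1 | 4,4-dimethylcyclohexa-2,5-dien-1-one | CC1(C)C=CC(=O)C=C1 | starting material
2 | (4-bromobut-1-yn-1-yl)trimethylsilane | C[Si](C)(C)C#CCCBr | starting material
3 | [4-(trimethylsilyl)but-3-yn-1-yl]magnesium bromide | C[Si](C)(C)C#CCC[Mg]Br | intermediate
4 | bis[4-(trimethylsilyl)but-3-yn-1-yl]zinc | C[Si](C)(C)C#CCC[Zn]CCC#C[Si](C)(C)C | intermediate
5 | zinc dienolate of 6, O-bound to [4-(trimethylsilyl)but-3-yn-1-yl]zinc, C6 configured as in 6 | CC1(C)C=CC(O[Zn]CCC#C[Si](C)(C)C)=C[C@H]1CCC#C[Si](C)(C)C | intermediate
6 | (5R)-4,4-dimethyl-5-[4-(trimethylsilyl)but-3-yn-1-yl]cyclohex-2-en-1-one | CC1(C)C=CC(=O)C[C@H]1CCC#C[Si](C)(C)C | intermediate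
7 | lithium dienolate of 6 (lithium (5R)-4,4-dimethyl-5-[4-(trimethylsilyl)but-3-yn-1-yl]cyclohexa-1,5-dien-1-olate) | CC1(C)C=CC(O[Li])=C[C@H]1CCC#C[Si](C)(C)C | intermediate
8 | (5R,6R)-4,4,6-trimethyl-5-[4-(trimethylsilyl)but-3-yn-1-yl]cyclohex-2-en-1-one (5,6-trans) | CC1(C)C=CC(=O)[C@H](C)[C@H]1CCC#C[Si](C)(C)C | intermediate
9 | lithium dienolate of 8 (C5 sp2, C6 configured as in 8) | CC1(C)C=CC(O[Li])=C(C)[C@H]1CCC#C[Si](C)(C)C | intermediate
10 | (3S)-2,4,4-trimethyl-3-[4-(trimethylsilyl)but-3-yn-1-yl]cyclohexa-1,5-dien-1-yl trifluoromethanesulfonate | CC1(C)C=CC(OS(=O)(=O)C(F)(F)F)=C(C)[C@H]1CCC#C[Si](C)(C)C | intermediate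
11 | trimethyl{4-[(1R)-2,6,6-trimethylcyclohexa-2,4-dien-1-yl]but-1-yn-1-yl}silane | CC1(C)C=CC=C(C)[C@H]1CCC#C[Si](C)(C)C | intermediate
12 | (6R)-6-(but-3-yn-1-yl)-1,5,5-trimethylcyclohexa-1,3-diene | CC1(C)C=CC=C(C)[C@H]1CCC#C | intermediate
13 | dimethyl{(1E)-2-methyl-4-[(1R)-2,6,6-trimethylcyclohexa-2,4-dien-1-yl]but-1-en-1-yl}alumane | CC1(C)C=CC=C(C)[C@H]1CC/C(C)=C/[Al](C)C | intermediate
14 | (2E)-3-methyl-5-[(1R)-2,6,6-trimethylcyclohexa-2,4-dien-1-yl]pent-2-en-1-ol | CC1(C)C=CC=C(C)[C@H]1CC/C(C)=C/CO | intermediate
15 | [(2R,3R)-3-methyl-3-{2-[(1R)-2,6,6-trimethylcyclohexa-2,4-dien-1-yl]ethyl}oxiran-2-yl]methanol | CC1(C)C=CC=C(C)[C@H]1CC[C@@](C)(O2)[C@H]2CO | intermediate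
16 | (3R)-3-methyl-5-[(1R)-2,6,6-trimethylcyclohexa-2,4-dien-1-yl]pentane-1,3-diol | CC1(C)C=CC=C(C)[C@H]1CC[C@@](C)(O)CCO | intermediate
17 | (3R)-3-methyl-5-[(1S,4R,7S)-1,8,8-trimethyl-2,3-dioxabicyclo[2.2.2]oct-5-en-7-yl]pentane-1,3-diol (peroxide bridge trans to the chain) | CC1(C)[C@H](O2)C=C[C@](C)(O2)[C@H]1CC[C@@](C)(O)CCO | intermediate
18 | (1S,2S,4R)-2-[(3R)-3,5-dihydroxy-3-methylpentyl]-1,3,3-trimethylcyclohexane-1,4-diol | CC1(C)[C@H](O)CC[C@](C)(O)[C@H]1CC[C@@](C)(O)CCO | intermediate
19 | umbelliferone (7-hydroxy-2H-chromen-2-one) | Oc1ccc2ccc(=O)oc2c1 | starting material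
20 | 7-({(3R)-5-[(1S,3R,6S)-3,6-dihydroxy-2,2,6-trimethylcyclohexyl]-3-hydroxy-3-methylpentyl}oxy)-2H-chromen-2-one | CC1(C)[C@H](O)CC[C@](C)(O)[C@H]1CC[C@@](C)(O)CCOc1ccc2ccc(=O)oc2c1 | target

## Step count and least certain steps

Total step count: 11. Longest linear sequence: 11 steps (1 and 2 to 20; umbelliferone 19 enters in the last step).

**Step 9 (key step).** The most likely failure is insufficient facial selectivity: part of the singlet oxygen could add syn to the chain through the half-chair with a pseudoaxial chain, and some ene-type hydroperoxidation at the C5 methyl could compete. The fallback replaces the small dienophile by a metal-mediated syn-1,4-difunctionalisation that is far more sensitive to sterics. It sets out from 16 and returns at 18.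
- Platinum-catalysed 1,4-diboration of 16 (bis(pinacolato)diboron, Pt(PPh3)4, toluene, 80 °C) should deliver both boron atoms from the metal to the face opposite the chain, giving the cis-1,4-bis(boronate) F1.
- Oxidation with NaOH/H2O2, which proceeds with retention at carbon, would give the cis-ene-diol F2.
- Hydrogenation of F2 (H2, Pd/C) would give 18.

**Step 1.** The functionalised alkyl group may transfer to the hindered β-carbon of the cross-conjugated dienone with too little enantioselectivity or too slowly. The fallback moves the asymmetric step to the benchmark mono-enone. It sets out from the zinc reagent 4 (from 2) and returns at 8, bypassing 6.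
- Commercial 4,4-dimethylcyclohex-2-en-1-one F3 would be used with the same catalyst, and the enolate quenched in the same flask with methyl iodide and DMPU. This is possible here because the product is saturated, and should give the trans ketone F4.
- Kinetic silylation on the CH2 side (LiN(iPr)2, Me3SiCl) would give the silyl enol ether F5.
- Saegusa–Ito oxidation with Pd(OAc)2 in acetonitrile would give 8.

**Step 6.** The Lewis-acidic AlMe3/zirconocene mixture may attack or isomerise the conjugated diene, or the alkenylalane may be captured sluggishly by paraformaldehyde. The fallback builds the trisubstituted alkene by hydroalumination instead of carboalumination. It sets out from 12 and returns at 14.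
- Deprotonation with n-BuLi and addition to paraformaldehyde would give the propargylic alcohol F6.
- Hydroxyl-directed trans-hydroalumination with NaAlH2(OCH2CH2OMe)2 and iodination with N-iodosuccinimide in the same flask would give the (Z)-iodoalkene F7.
- Coupling with Me2CuLi, with retention of geometry, would give 14.

**Step 10.** If the O–O bond is cleaved before the C=C bond is saturated, the allylic C–O bonds may be hydrogenolysed, or the metal may induce peroxide rearrangement. The fallback separates the two reductions and avoids a hydrogenation catalyst. It sets out from 17 and returns at 18.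
- Diimide, generated from dipotassium azodicarboxylate (KO2CN=NCO2K) and acetic acid, would saturate the strained double bond and leave the peroxide intact, giving F8.
- Zn in acetic acid would then cleave the O–O bond to give 18.

**Step 11.** Conversion may be incomplete on the polar tetraol, or the wrong hydroxyl may be activated. The fallback replaces the redox condensation by a two-step phenoxide alkylation. It sets out from 18 and returns at 20.
- Selective sulfonylation of the primary C11 hydroxyl (4-toluenesulfonyl chloride, pyridine, 0 °C) would give tosylate F9.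
- Displacement with 19 and K2CO3 in DMF would give 20.

## Further compounds

F1 | step 9 | (3R)-3-methyl-5-[2,6,6-trimethyl-2,5-bis(4,4,5,5-tetramethyl-1,3,2-dioxaborolan-2-yl)cyclohex-3-en-1-yl]pentane-1,3-diol, both boryl groups cis to each other and trans to the chain, C6 as in 16 | CC1(C)[C@H](B2OC(C)(C)C(C)(C)O2)C=C[C@](C)(B3OC(C)(C)C(C)(C)O3)[C@H]1CC[C@@](C)(O)CCO
F2 | step 9 | (1S,4R,6S)-6-[(3R)-3,5-dihydroxy-3-methylpentyl]-1,5,5-trimethylcyclohex-2-ene-1,4-diol | CC1(C)[C@H](O)C=C[C@](C)(O)[C@H]1CC[C@@](C)(O)CCO
F3 | step 1 | 4,4-dimethylcyclohex-2-en-1-one (commercial) | CC1(C)CCC(=O)C=C1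
F4 | step 1 | (2R,3R)-2,4,4-trimethyl-3-[4-(trimethylsilyl)but-3-yn-1-yl]cyclohexan-1-one (2,3-trans) | CC1(C)CCC(=O)[C@H](C)[C@H]1CCC#C[Si](C)(C)C
F5 | step 1 | trimethyl({(5R,6R)-4,4,6-trimethyl-5-[4-(trimethylsilyl)but-3-yn-1-yl]cyclohex-1-en-1-yl}oxy)silane | CC1(C)CC=C(O[Si](C)(C)C)[C@H](C)[C@H]1CCC#C[Si](C)(C)C
F6 | step 6 | 5-[(1R)-2,6,6-trimethylcyclohexa-2,4-dien-1-yl]pent-2-yn-1-ol | CC1(C)C=CC=C(C)[C@H]1CCC#CCO
F7 | step 6 | (2Z)-3-iodo-5-[(1R)-2,6,6-trimethylcyclohexa-2,4-dien-1-yl]pent-2-en-1-ol | CC1(C)C=CC=C(C)[C@H]1CC/C(I)=C/CO
F8 | step 10 | (3R)-3-methyl-5-[(1S,4R,6S)-1,5,5-trimethyl-2,3-dioxabicyclo[2.2.2]octan-6-yl]pentane-1,3-diol | CC1(C)[C@H](O2)CC[C@](C)(O2)[C@H]1CC[C@@](C)(O)CCO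
F9 | step 11 | (3R)-5-[(1S,3R,6S)-3,6-dihydroxy-2,2,6-trimethylcyclohexyl]-3-hydroxy-3-methylpentyl 4-methylbenzenesulfonate | CC1(C)[C@H](O)CC[C@](C)(O)[C@H]1CC[C@@](C)(O)CCOS(=O)(=O)c1ccc(C)cc1
A1 | alternative 1 | (2S,4R)-4-[(tert-butyldimethylsilyl)oxy]-3,3-dimethyl-2-[4-(trimethylsilyl)but-3-yn-1-yl]cyclohexan-1-one | CC1(C)[C@H](O[Si](C)(C)C(C)(C)C)CCC(=O)[C@H]1CCC#C[Si](C)(C)C
A2 | alternative 1 | (1R,2S,4R)-4-[(tert-butyldimethylsilyl)oxy]-1,3,3-trimethyl-2-[4-(trimethylsilyl)but-3-yn-1-yl]cyclohexan-1-ol (C5 epimer, hydroxyl cis to the chain) | CC1(C)[C@H](O[Si](C)(C)C(C)(C)C)CC[C@@](C)(O)[C@H]1CCC#C[Si](C)(C)C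
A3 | alternative 2 | 7-({(3R,6E)-9-[(2S)-3,3-dimethyloxiran-2-yl]-3-hydroxy-3,7-dimethylnon-6-en-1-yl}oxy)-2H-chromen-2-one | CC1(C)O[C@H]1CC/C(C)=C/CC[C@@](C)(O)CCOc2ccc3ccc(=O)oc3c2
A4 | alternative 2 | 7-({(3R)-5-[(1S,3S,6S)-3,6-dihydroxy-2,2,6-trimethylcyclohexyl]-3-hydroxy-3-methylpentyl}oxy)-2H-chromen-2-one (C2 epimer of 20) | CC1(C)[C@@H](O)CC[C@](C)(O)[C@H]1CC[C@@](C)(O)CCOc1ccc2ccc(=O)oc2c1
A5 | alternative 3 | 7-{[(3R,6E,8Z)-3-hydroxy-3,7,11-trimethyldodeca-6,8,10-trien-1-yl]oxy}-2H-chromen-2-one | CC(C)=C/C=C\C(C)=C\CC[C@@](C)(O)CCOc1ccc2ccc(=O)oc2c1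
A6 | alternative 3 | 7-{[(3R)-3-hydroxy-3-methyl-5-(2,6,6-trimethylcyclohexa-2,4-dien-1-yl)pentyl]oxy}-2H-chromen-2-one, both epimers at the ring CH | CC1(C)C=CC=C(C)C1CC[C@@](C)(O)CCOc2ccc3ccc(=O)oc3c2
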